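**Plan**

- Retrosynthetic cuts, in order: the C11–O aryl ether (umbelliferone), the C9–C11 bond (methylene on a C9 ketone), the second C4 methyl, then C1–C10 and C4–C5 of ring A together.
- Enabling feature: ring B (C5–C10), with its C8 methyl, C7=C8 alkene, C10 methyl and a C9 carbonyl, is 4,4-dimethoxy-2,6-dimethylcyclohexa-2,5-dienone. Its second enone alkene (C5=C10) is a dienophile for a 2-silyloxydiene that brings C1–C4 with oxygen on C3.
- Forward: ring B is bought as a phenol and ring A is closed onto it by a catalytic asymmetric Diels–Alder reaction. Ring A is then adjusted (enone, C4 methylation, hydrogenation), the ketal opened, C6 deoxygenated through its γ-acetate, C9 methylenated and hydroborated, and the coumarin attached last.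
- Stereochemistry: C10 from the chiral catalyst; C5 by equilibration to the trans ring fusion through the C6 ketone; C3 by axial hydride attack; C9 by hydroboration anti to the axial C10 methyl.

Key step: step 3

Assumption: the (S)-configured oxazaborolidinium ion is taken to expose the enone face that gives (10R)-5; should the sense of induction be the opposite, its (R)-antipode is used unchanged.

Locants are those of the drimane skeleton: ring A = C1–C5/C10, ring B = C5–C10, C4 carries the ring-A methyl(s), C8 the vinylic methyl, C10 the angular methyl, C11 is the carbon on C9. "Syn" and "anti" refer to the face of the C10 methyl.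

**Route**

Step 1
Reactants: 1 4-methoxy-2,6-dimethylphenol
Product: 2 4,4-dimethoxy-2,6-dimethylcyclohexa-2,5-dien-1-one
Conditions: PhI(OAc)2 (1.1 equiv), MeOH, 0 °C → rt
Reagents that add atoms: methanol, CO
Why: Hypervalent-iodine oxidative dearomatisation, in which the phenol bound to iodine loses iodobenzene and methanol traps the resulting cation at the methoxy-bearing para carbon, the standard route to p-quinone monoketals.

Step 2
Reactants: 3 ethyl vinyl ketone (pent-1-en-3-one)
Product: 4 (Z)-3-(triisopropylsilyloxy)penta-1,3-diene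
Conditions: TIPSOTf, Et3N, Et2O, 0 °C → rt
Reagents that add atoms: triisopropylsilyl triflate, CC(C)[Si](C(C)C)(C(C)C)OS(=O)(=O)C(F)(F)F
Why: Soft enolisation (O-silylation, then amine deprotonation of the only α-CH2) gives the 2-silyloxydiene, and the bulky silyloxy group favours the Z enol ether with the methyl outside.

Step 3
Reactants: 2 4,4-dimethoxy-2,6-dimethylcyclohexa-2,5-dien-1-one; 4 (Z)-3-(triisopropylsilyloxy)penta-1,3-diene
Product: 5 cis-fused adduct (4R,5S,10R)-6,6-dimethoxy-4,8,10-trimethyl-3-(triisopropylsilyloxy)decalin-2,7-dien-9-one (H4 H5 and the C10 methyl syn)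
Conditions: 20 mol % oxazaborolidinium triflimide from (S)-1-(2-methylphenyl)-3,3-diphenyltetrahydro-1H,3H-pyrrolo[1,2-c][1,3,2]oxazaborole and HN(SO2CF3)2, 4 (1.5 equiv), CH2Cl2, −78 → −20 °C
Reagents that add atoms: none
Why: The boron cation binds the single carbonyl of 2 and lowers the LUMO of one enone so that the β-CH (future C5) is the electrophilic terminus; the siloxy-activated, methyl-bearing diene terminus C4 bonds there first and C1 closes onto the methylated α-carbon C10 in a concerted, asynchronous endo [4+2] cycloaddition. The closest known reaction type is the oxazaborolidinium-catalysed Diels–Alder addition of 2-silyloxydienes to quinones and quinone monoketals. Ring A closes as a six-membered carbocycle by suprafacial [4+2] cycloaddition that forms C1–C10 and C4–C5 in one operation. C10 is set by the catalyst, which selects between the enantiotopic enone faces; C5 follows from suprafacial addition to the ring alkene (H5 syn to the C10 methyl), and C4 from the endo orientation of the carbonyl-bearing ring together with the Z diene geometry, which puts the C4 methyl outside and H4 syn to H5. The step needs regio-, endo- and enantioselectivity: regiochemistry is secured by matching the donor-substituted diene terminus with the carbonyl-polarised β-carbon, endo selectivity by the Lewis-acid-bound carbonyl, and enantioselectivity rests on the catalyst alone. Only C10 must be right, because C4 becomes quaternary and C5 is epimerised later.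

Step 4
Reactants: 5 cis-fused silyl enol ether adduct
Product: 6 cis-fused (4R,5S,10R)-6,6-dimethoxy-4,8,10-trimethyldecalin-1,7-diene-3,9-dione
Conditions: Pd(OAc)2 (1.1 equiv), MeCN, rt → 40 °C
Reagents that add atoms: none
Why: Saegusa–Ito oxidation: divalent palladium replaces silicon at C2 of the C2=C3 enol ether and β-hydride elimination of H1 gives the C1=C2 enone, which leaves C4 as the only enolisable carbon of ring A.

Step 5
Reactants: 6 cis-fused dienedione ketal
Product: 8 cis-fused (5S,10R)-6,6-dimethoxy-4,4,8,10-tetramethyldecalin-1,7-diene-3,9-dione, via lithium C3–C4 enolate 7 (not isolated)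
Conditions: LiN(iPr)2 (LDA), THF, −78 °C; MeI, DMPU, −78 → 0 °C
Reagents that add atoms: iodomethane, CI
Why: Kinetic α′-deprotonation of the cyclohexenone (C10 is quaternary, so no γ-hydrogen competes, and the C9 enone has no acidic hydrogen) gives the cross-conjugated enolate, whose C-methylation makes C4 the gem-dimethyl carbon and removes its stereocentre (enone α′-alkylation).

Step 6
Reactants: 8 cis-fused 4,4-dimethyl dienedione ketal
Product: 9 cis-fused (5S,10R)-6,6-dimethoxy-4,4,8,10-tetramethyldecal-7-ene-3,9-dione
Conditions: H2 (1 atm), RhCl(PPh3)3 (5 mol %), PhMe/EtOH, rt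
Reagents that add atoms: none
Why: Homogeneous hydrogenation with RhCl(PPh3)3 reduces the cis-disubstituted C1=C2 enone alkene far faster than the trisubstituted, ketal-flanked C7=C8 alkene, as in the selective 1,2-reduction of steroidal 1,4-dien-3-ones.

Step 7
Reactants: 9 cis-fused keto enone ketal
Product: 11 trans-fused (5R,10R)-4,4,8,10-tetramethyldecal-7-ene-3,6,9-trione, via cis-fused trione 10 (not isolated)
Conditions: 2 M aq HCl, THF, rt → 50 °C
Reagents that add atoms: water, O
Why: Acid hydrolysis of the dimethyl ketal unveils the C6 ketone of an ene-1,4-dione, and acid-catalysed enolisation toward C5 (its only α-hydrogen) equilibrates the ring fusion to the trans-decalin, expected to be the more stable isomer as with other angularly methylated enedione adducts.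

Step 8
Reactants: 11 trans-fused trione
Product: 12 (3R,5R,6S,10R)-3,6-dihydroxy-4,4,8,10-tetramethyldecal-7-en-9-one (C3–OH equatorial and syn; C6–OH expected syn but its configuration is irrelevant)
Conditions: NaBH4, MeOH/CH2Cl2, −78 → 0 °C
Reagents that add atoms: none
Why: Borohydride reduction: hydride adds 1,2 to the unhindered, doubly activated C6 carbonyl and axially (anti to the C10 and axial C4 methyls) to the C3 ketone, giving the equatorial C3 alcohol, while the C9 carbonyl between quaternary C10 and the C8 methyl is left, in line with the known preference of angular-methyl quinone adducts for reduction at the remote carbonyl.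

Step 9
Reactants: 12 dihydroxy enone
Product: 13 (3R,5R,6S,10R)-3,6-diacetoxy-4,4,8,10-tetramethyldecal-7-en-9-one
Conditions: Ac2O, DMAP, Et3N, CH2Cl2, rt → 40 °C
Reagents that add atoms: acetic anhydride, CC(=O)OC(C)=O
Why: DMAP-catalysed acylation esterifies both secondary alcohols; the C3 acetate is the ester of the target and the C6 acetate is the leaving group for the next step.

Step 10
Reactants: 13 diacetoxy enone
Product: 14 (3R,5R,10R)-3-acetoxy-4,4,8,10-tetramethyldecal-7-en-9-one (3-acetoxy-11-nordrim-7-en-9-one)
Conditions: Zn dust, AcOH, 90 °C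
Reagents that add atoms: none
Why: Vinylogous α-acyloxy ketone reduction: electron transfer from zinc to the enone expels the γ-acetate at C6 to give the C9 dienol, which in hot acetic acid reprotonates at C6 to the C7=C8 enone, the only conjugated isomer possible because C10 is quaternary; the unactivated C3 acetate stays.

Step 11
Reactants: 14 3-acetoxy enone
Product: 15 (3R,5S,10R)-3-acetoxydrima-7,9(11)-diene
Conditions: Zn, CH2Br2, TiCl4, THF/CH2Cl2, 0 °C → rt
Reagents that add atoms: dibromomethane, BrCBr
Why: Takai–Lombardo methylenation: the non-basic gem-dimetallic methylene reagent adds to hindered ketones and does not attack esters, so C9=O becomes the exocyclic C9=C11 alkene with the acetate intact.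

Step 12
Reactants: 15 3-acetoxy diene
Product: 17 (3R,5S,9R,10R)-3-acetoxydrim-7-en-11-ol, via B-alkyl-9-borabicyclononane 16 (not isolated)
Conditions: 9-borabicyclo[3.3.1]nonane (9-BBN), THF, 65 °C; then 30% H2O2, aq NaOAc, 0 °C → rt
Reagents that add atoms: hydrogen peroxide, OO
Why: Hydroboration–oxidation: 9-BBN adds only to the 1,1-disubstituted exocyclic alkene with boron on the terminal C11 and delivers hydrogen to C9 anti to the axial C10 methyl, so C11 ends syn to that methyl, and buffered peroxide oxidises the C–B bond with retention while sparing the acetate.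

Step 13
Reactants: 17 3-acetoxydrim-7-en-11-ol; 18 umbelliferone (7-hydroxycoumarin)
Product: 19 7-{[(3R,5S,9R,10R)-3-acetoxydrim-7-en-11-yl]oxy}coumarin (target)
Conditions: PPh3, DIAD, THF, 0 °C → rt
Reagents that add atoms: none
Why: Mitsunobu etherification: the primary C11 alcohol is activated as its alkoxyphosphonium ion and displaced in an SN2 reaction by the acidic 7-hydroxyl of umbelliferone, so no stereocentre is touched and the acetate and lactone are inert.

**Compound list**

1 | 4-methoxy-2,6-dimethylphenol | COc1cc(C)c(O)c(C)c1 | starting material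
2 | 4,4-dimethoxy-2,6-dimethylcyclohexa-2,5-dien-1-one | COC1(OC)C=C(C)C(=O)C(C)=C1 | intermediate
3 | ethyl vinyl ketone (pent-1-en-3-one) | CCC(=O)C=C | starting material
4 | (Z)-3-(triisopropylsilyloxy)penta-1,3-diene | C=C/C(O[Si](C(C)C)(C(C)C)C(C)C)=C/C | intermediate
5 | cis-fused (4R,5S,10R)-6,6-dimethoxy-4,8,10-trimethyl-3-(triisopropylsilyloxy)decalin-2,7-dien-9-one | CC(C)[Si](C(C)C)(C(C)C)OC1=CC[C@@]2(C)C(=O)C(C)=CC(OC)(OC)[C@H]2[C@H]1C | intermediate
6 | cis-fused (4R,5S,10R)-6,6-dimethoxy-4,8,10-trimethyldecalin-1,7-diene-3,9-dione | O=C1C=C[C@@]2(C)C(=O)C(C)=CC(OC)(OC)[C@H]2[C@H]1C | intermediate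
7 | lithium C3–C4 enolate of 6 | [Li]OC1C=C[C@@]2(C)C(=O)C(C)=CC(OC)(OC)[C@H]2C=1C | intermediate (not isolated)
8 | cis-fused (5S,10R)-6,6-dimethoxy-4,4,8,10-tetramethyldecalin-1,7-diene-3,9-dione | O=C1C=C[C@@]2(C)C(=O)C(C)=CC(OC)(OC)[C@H]2C1(C)C | intermediate
9 | cis-fused (5S,10R)-6,6-dimethoxy-4,4,8,10-tetramethyldecal-7-ene-3,9-dione | O=C1CC[C@@]2(C)C(=O)C(C)=CC(OC)(OC)[C@H]2C1(C)C | intermediate
10 | cis-fused (5S,10R)-4,4,8,10-tetramethyldecal-7-ene-3,6,9-trione | O=C1CC[C@@]2(C)C(=O)C(C)=CC(=O)[C@H]2C1(C)C | intermediate (not isolated)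
11 | trans-fused (5R,10R)-4,4,8,10-tetramethyldecal-7-ene-3,6,9-trione | O=C1CC[C@@]2(C)C(=O)C(C)=CC(=O)[C@@H]2C1(C)C | intermediate
12 | (3R,5R,6S,10R)-3,6-dihydroxy-4,4,8,10-tetramethyldecal-7-en-9-one | O[C@@H]1CC[C@@]2(C)C(=O)C(C)=C[C@H](O)[C@@H]2C1(C)C | intermediate
13 | (3R,5R,6S,10R)-3,6-diacetoxy-4,4,8,10-tetramethyldecal-7-en-9-one | CC(=O)O[C@@H]1CC[C@@]2(C)C(=O)C(C)=C[C@H](OC(C)=O)[C@@H]2C1(C)C | intermediate
14 | (3R,5R,10R)-3-acetoxy-4,4,8,10-tetramethyldecal-7-en-9-one | CC(=O)O[C@@H]1CC[C@@]2(C)C(=O)C(C)=CC[C@@H]2C1(C)C | intermediate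
15 | (3R,5S,10R)-3-acetoxydrima-7,9(11)-diene | CC(=O)O[C@@H]1CC[C@@]2(C)C(=C)C(C)=CC[C@@H]2C1(C)C | intermediate
16 | B-[(3-acetoxydrim-7-en-11-yl)]-9-borabicyclo[3.3.1]nonane (C11 syn to the C10 methyl) | CC(=O)O[C@@H]1CC[C@@]2(C)[C@H](CB3C4CCCC3CCC4)C(C)=CC[C@@H]2C1(C)C | intermediate (not isolated)
17 | (3R,5S,9R,10R)-3-acetoxydrim-7-en-11-ol | CC(=O)O[C@@H]1CC[C@@]2(C)[C@H](CO)C(C)=CC[C@@H]2C1(C)C | intermediate
18 | umbelliferone (7-hydroxycoumarin) | Oc1ccc2ccc(=O)oc2c1 | starting material
19 | 7-{[(3R,5S,9R,10R)-3-acetoxydrim-7-en-11-yl]oxy}coumarin | CC(=O)O[C@@H]1CC[C@@]2(C)[C@H](COc3ccc4ccc(=O)oc4c3)C(C)=CC[C@@H]2C1(C)C | target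

**Step count and risks**

Total: 13 steps. Longest linear sequence: 12 steps (1 → 19 through steps 1 and 3–13; equally from 3 through steps 2–13).

Steps most likely to fail:

1. Step 3. The α-methylated, ketal-flanked enone may add sluggishly, the strong acid may ionise the ketal, or the enantiotopic faces may be poorly discriminated because the dienone offers no α-C–H contact to the catalyst. Fallback (auxiliary control in place of catalyst control): starting from 2, ketal exchange with (R,R)-hydrobenzoin (BF3·OEt2, DME) would give the C2-symmetric spiro-dioxolane dienone F1, whose enone faces are diastereotopic. Cycloaddition with 4 promoted by Me2AlCl would give the dioxolane adduct F2 (diastereomers separable; the (S,S)-diol is used if the wrong face proves to be shielded). F2 is carried through the chemistry of steps 4–6 as the C1=C2 enone F3, its lithium enolate F4, the gem-dimethyl enone F5 and the saturated C3 ketone F6. Aqueous acid then removes the auxiliary and the sequence comes back to the route at 10, which equilibrates to 11 as in step 7.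

2. Step 7. The cis-to-trans equilibration at C5 may stall or lie on the cis side because of the C4 gem-dimethyl group. Fallback (kinetic in place of thermodynamic control): from 10, TBSOTf/Et3N would give the bis(silyl enol ether) F7 (C2=C3 and C5=C6), and protonolysis with HF·pyridine at −78 °C should deliver the proton to C5 anti to the C10 methyl, returning to the route at 11.

3. Step 8. The C9 carbonyl may be over-reduced, or the enedione reduced in the conjugate sense, while the slower C3 ketone is being reduced. Fallback (the two reductions are decoupled): from 11, exhaustive 1,2-reduction with NaBH4/CeCl3·7H2O would give the triol F8; MnO2 would re-oxidise both allylic alcohols to the 3-hydroxy enedione F9, and one hydride equivalent of NaBH4 at −78 °C would then reduce only the C6 carbonyl, returning to the route at 12.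

**Further compounds**

F1 | step 3 | (2R,3R)-7,9-dimethyl-2,3-diphenyl-1,4-dioxaspiro[4.5]deca-6,9-dien-8-one | CC1=CC2(C=C(C)C1=O)O[C@H](c1ccccc1)[C@@H](c1ccccc1)O2
F2 | step 3 | cis-fused C3 silyl enol ether adduct with the C6 (R,R)-diphenyldioxolane | CC(C)[Si](C(C)C)(C(C)C)OC1=CC[C@@]2(C)C(=O)C(C)=CC3(O[C@H](c4ccccc4)[C@@H](c4ccccc4)O3)[C@H]2[C@H]1C
F3 | step 3 | cis-fused 1,7-diene-3,9-dione with the C6 (R,R)-diphenyldioxolane | O=C1C=C[C@@]2(C)C(=O)C(C)=CC3(O[C@H](c4ccccc4)[C@@H](c4ccccc4)O3)[C@H]2[C@H]1C
F4 | step 3 | lithium C3–C4 enolate of F3 | [Li]OC1C=C[C@@]2(C)C(=O)C(C)=CC3(O[C@H](c4ccccc4)[C@@H](c4ccccc4)O3)[C@H]2C=1C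
F5 | step 3 | cis-fused 4,4-dimethyl-1,7-diene-3,9-dione with the C6 (R,R)-diphenyldioxolane | O=C1C=C[C@@]2(C)C(=O)C(C)=CC3(O[C@H](c4ccccc4)[C@@H](c4ccccc4)O3)[C@H]2C1(C)C
F6 | step 3 | cis-fused 4,4-dimethyl-7-ene-3,9-dione with the C6 (R,R)-diphenyldioxolane | O=C1CC[C@@]2(C)C(=O)C(C)=CC3(O[C@H](c4ccccc4)[C@@H](c4ccccc4)O3)[C@H]2C1(C)C
F7 | step 7 | (10R)-3,6-bis(tert-butyldimethylsilyloxy)-4,4,8,10-tetramethyldecalin-2,5,7-trien-9-one | CC(C)(C)[Si](C)(C)OC1=CC[C@@]2(C)C(=O)C(C)=CC(O[Si](C)(C)C(C)(C)C)=C2C1(C)C
F8 | step 8 | (3R,5R,10R)-4,4,8,10-tetramethyldecal-7-ene-3,6,9-triol (C6 and C9 epimers) | O[C@@H]1CC[C@@]2(C)C(O)C(C)=CC(O)[C@@H]2C1(C)C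
F9 | step 8 | (3R,5R,10R)-3-hydroxy-4,4,8,10-tetramethyldecal-7-ene-6,9-dione | O[C@@H]1CC[C@@]2(C)C(=O)C(C)=CC(=O)[C@@H]2C1(C)C
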